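The earlier runs and the new flask stem from a simulated flask from invented constants, and the scatter is random.

Tuesday's run at 0.80 M shows what Friday's flask at 0.40 M has not shown so far: target stands level, 13.0 % at 12.0 h and 13.4 % at 20.0 h, while substrate goes on falling.

| flask | substrate | remark | time |
|---|---|---|---|
| Friday's | 0.40 M | the very flask that is asked about, followed so far |  |
| Tuesday's | 0.80 M | run made earlier |  |
| flask | 0.40 M |  | 30 h |

- Friday's (time / h: substrate / %, target / %): 0.500: 97.2, 1.8; 1.33: 94.5, 3.7; 2.50: 90.1, 7.3; 4.00: 84.3, 10.0; 5.00: 80.3, 11.8
- Tuesday's (time / h: substrate / %, target / %): 4.00: 82.6, 8.1; 8.00: 65.5, 11.2; 12.0: 51.4, 13.0; 15.0: 42.5, 13.4; 20.0: 30.9, 13.4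

(each reading ± 0.3 percentage points)

- the analysis behind the earlier runs scatters by 0.3 percentage points, standard deviation
- in a conversion other conformer counts as not yet reacted
- the reaction counts as stopped when no species that holds the substrate changes by six tenths of a point or more over the second half of the time

1. why nothing more happens at 30 h, or that something still does (other conformer counts as not reacted) (it is still moving / all of the substrate has reacted / forward and back rates have come level)
2. part of the substrate that has turned into other species by 30 h (other conformer does not count)
3. how much target there is at 30 h, in percent of the substrate charged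

Two chemists dispute Friday's flask. The first takes substrate as plain first order and reads its half-life from Friday's last reading as 15.8 h. Then 30 h is 1.90 half-lives, so 26.8 % of the substrate remains. If target keeps Friday's share of 59.9 % of what has reacted, it reaches 43.8 %.

The second points to Tuesday's run, where substrate falls faster once target stands level. Between 12.0 h and 20.0 h he reads 10.9 h. This is the plateau half-life, the time in which substrate halves while [target] stands level, a pseudo-first-order loss. On his view [target] stays near 0.107 M, which is 26.8 % of Friday's charge. Counted from Friday's last reading, the plateau half-life leaves 16.4 % of the substrate.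

My own reckoning lies between them. Friday's [target] was 0.0472 M at 5.00 h, less than Tuesday's, so I take the mean of the two half-lives, which leaves 21.1 % of the substrate. Even the longer half-life takes 25 percentage points off substrate over the second half of the time, so Friday's flask should not have stopped.

The forecast, which is the second chemist's own and not the plateau count above, stands on the ground that “Substrate loss also speeds up as target builds” and reads: it is still moving, conversion 79 % (74 % to 84 %) and target 23 % (20.5 % to 25.5 %).

The simulation gives it is still moving, conversion 76.9 % and target 20.3 %.

    substrate ⇌ other conformer (K = 0.660, k = 1.70 × 10⁻⁶ s⁻¹)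
    substrate → target (k = 9.10 × 10⁻⁶ s⁻¹)
    other conformer → isomer of the product (k = 1.30 × 10⁻⁵ s⁻¹)
    target → over-reaction product (k = 5.30 × 10⁻⁶ s⁻¹)
    substrate + target → side product (k = 6.40 × 10⁻⁵ M⁻¹ s⁻¹)
    2 other conformer → self-condensation product (k = 1.30 × 10⁻⁴ M⁻¹ s⁻¹)

Substrate in Friday's flask stands at 20.0 % at 30.0 h. The first chemist's constant half-life comes close early: at 6.00 h it gives 76.9 % against 76.1 % in Friday's flask. Started from that flask's 46.8 % at 15.0 h, the plateau half-life gives 18.0 % at 30 h. Carried on from 20.0 % to 72.0 h, it gives 1.38 %, and the same flask read then holds 2.26 %.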